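**Retrosynthetic overview**

1. The only ring (14-membered) is closed last: C3=C4 by intramolecular Horner–Wadsworth–Emmons olefination of aldehyde–phosphonoacetate 20.
2. C4–C5 by phosphonoacetate alkylation; C8–C9, C6–C7 and the 7Z olefin by Normant carbocupration of propyne followed by oxirane opening.
3. C10–C11, the C12 methyl group and the 11E olefin by Zr-catalysed carboalumination of alkyne 10 (from the methyl ketone) followed by oxirane opening.
4. Side chain: the C17–C18 bond is made by a thermal [3,3] Cope rearrangement (7 → 8) of a 1,1-dimethylallyl precursor; this precursor carries no trisubstituted side-chain olefin, so the ring olefin of the limonene skeleton can be cleaved selectively beforehand.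
5. The C1 stereocentre is bought as (R)-limonene; its ring C=C is cleaved to the C3 aldehyde and the C12 ketone.

Numbering used in the text: macrocycle C1 (stereocentre) to C14, CO2Me on C4, CH3 on C8 and C12; side chain C15(=C16H2)–C17H2–C18H2–C19H=C20(CH3)2. Assumption: (R)-limonene, prenylmagnesium chloride, propyne, oxirane, Me3Al and trimethyl phosphonoacetate are purchased.

**Route**

Step 1
Reactants: 1 (R)-(+)-limonene
Product: 3 (4R)-4-(3-bromoprop-1-en-2-yl)-1-methylcyclohex-1-ene, via 10-lithiolimonene 2 (not isolated)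
Conditions: n-BuLi, TMEDA, hexane, rt, 24 h; then added to BrCH2CH2Br, THF, −78 °C
Reagents that add atoms: 1,2-dibromoethane BrCCBr
Why: Allylic metalation with n-BuLi·TMEDA takes place at the isopropenyl methyl group and the symmetric allyllithium is brominated by halogen transfer, leaving the C4 stereocentre untouched.

Step 2
Reactants: 3 (4R)-4-(3-bromoprop-1-en-2-yl)-1-methylcyclohex-1-ene
Product: 4 (4R)-4-(4,4-dimethylhexa-1,5-dien-2-yl)-1-methylcyclohex-1-ene
Conditions: prenylMgCl (1.5 equiv), THF, −20 °C → rt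
Reagents that add atoms: (3-methylbut-2-en-1-yl)magnesium chloride CC(C)=CC[Mg]Cl
Why: Allyl–allyl coupling in which the allylic Grignard reagent attacks through its γ-carbon (SE2'), giving the 1,1-dimethylallyl 1,5-diene whose terminal vinyl group is inert in the next oxidation.

Step 3
Reactants: 4 (4R)-4-(4,4-dimethylhexa-1,5-dien-2-yl)-1-methylcyclohex-1-ene
Product: 6 (3R)-3-(4,4-dimethylhexa-1,5-dien-2-yl)-6-oxoheptanal, via ring 1,2-epoxide 5 (not isolated)
Conditions: m-CPBA (1.05 equiv), NaHCO3, CH2Cl2, 0 °C; then H5IO6, THF–H2O, 0 °C → rt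
Reagents that add atoms: m-CPBA O=C(OO)c1cccc(Cl)c1; water O
Why: Prilezhaev epoxidation selects the trisubstituted ring olefin over the 1,1-disubstituted and monosubstituted ones, and periodic acid opens and cleaves the epoxide (Malaprade cleavage) without touching the β-stereocentre.

Step 4
Reactants: 6 (3R)-3-(4,4-dimethylhexa-1,5-dien-2-yl)-6-oxoheptanal
Product: 7 (5R)-7,7-dimethoxy-5-(4,4-dimethylhexa-1,5-dien-2-yl)heptan-2-one
Conditions: HC(OMe)3, MeOH, CeCl3·7H2O (cat.), rt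
Reagents that add atoms: trimethyl orthoformate COC(OC)OC; methanol CO
Why: Chemoselective (Luche-type) acetalisation, the aldehyde reacting much faster than the methyl ketone.

Step 5
Reactants: 7 (5R)-7,7-dimethoxy-5-(4,4-dimethylhexa-1,5-dien-2-yl)heptan-2-one
Product: 8 (5R)-7,7-dimethoxy-5-(6-methylhepta-1,5-dien-2-yl)heptan-2-one
Conditions: PhMe (degassed), BHT, 195 °C, sealed tube, 6 h
Reagents that add atoms: none
Why: Thermal [3,3]-sigmatropic Cope rearrangement through a chair transition state forms the C17–C18 bond and converts the 1,1-dimethylallyl group into the homoprenyl chain, driven by the new trisubstituted olefin and loss of the quaternary carbon; the stereocentre is outside the rearranging array.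

Step 6
Reactants: 8 (5R)-7,7-dimethoxy-5-(6-methylhepta-1,5-dien-2-yl)heptan-2-one
Product: 10 (5R)-7,7-dimethoxy-5-(6-methylhepta-1,5-dien-2-yl)hept-1-yne, via enol phosphate 9 (not isolated)
Conditions: LDA (1.1 equiv), THF, −78 °C; ClP(O)(OEt)2; LDA (2.3 equiv), −78 °C → rt; H2O
Reagents that add atoms: none
Why: Negishi conversion of a methyl ketone into a terminal alkyne (kinetic enolate, enol phosphate, β-elimination); the former ketone methyl carbon becomes C11.

Step 7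
Reactants: 10 (5R)-7,7-dimethoxy-5-(6-methylhepta-1,5-dien-2-yl)hept-1-yne
Product: 12 (3E,7R)-9,9-dimethoxy-4-methyl-7-(6-methylhepta-1,5-dien-2-yl)non-3-en-1-ol, via alkenylalane 11 (not isolated)
Conditions: Me3Al (2.5 equiv), Cp2ZrCl2 (0.25 equiv), H2O (1 equiv), CH2Cl2, −23 °C; n-BuLi, −78 °C; oxirane, −78 → 0 °C; aq. Rochelle salt
Reagents that add atoms: trimethylaluminium C[Al](C)C; oxirane C1CO1
Why: Negishi Zr-catalysed syn-carboalumination adds CH3 and Al across the alkyne with high regio- and E-selectivity, and the derived alanate opens oxirane with retention, which sets the 11E olefin.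

Step 8
Reactants: 12 (3E,7R)-9,9-dimethoxy-4-methyl-7-(6-methylhepta-1,5-dien-2-yl)non-3-en-1-ol
Product: 13 (3E,7R)-1-bromo-9,9-dimethoxy-4-methyl-7-(6-methylhepta-1,5-dien-2-yl)non-3-ene
Conditions: CBr4, PPh3, 2,6-lutidine, CH2Cl2, 0 °C
Reagents that add atoms: carbon tetrabromide BrC(Br)(Br)Br
Why: Appel bromination of the primary alcohol, buffered so that the acetal and the olefins survive.

Step 9
Reactants: 13 (3E,7R)-1-bromo-9,9-dimethoxy-4-methyl-7-(6-methylhepta-1,5-dien-2-yl)non-3-ene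
Product: 17 (3Z,7E,11R)-13,13-dimethoxy-4,8-dimethyl-11-(6-methylhepta-1,5-dien-2-yl)trideca-3,7-dien-1-ol, via Grignard reagent 14 (not isolated), via alkylcopper 15 (not isolated), via Z-alkenylcopper 16 (not isolated)
Conditions: Mg, Et2O; CuBr·SMe2, Et2O–Me2S, −45 °C; propyne, −25 °C, 48 h; LiC≡C-nPr, HMPA, oxirane, −40 → 0 °C; aq. NH4Cl
Reagents that add atoms: propyne CC#C; oxirane C1CO1
Why: Normant syn-carbocupration of propyne places the chain and copper cis, and the alkenylcuprate opens oxirane with retention, which sets the 7Z olefin and adds C5–C6.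

Step 10
Reactants: 17 (3Z,7E,11R)-13,13-dimethoxy-4,8-dimethyl-11-(6-methylhepta-1,5-dien-2-yl)trideca-3,7-dien-1-ol
Product: 18 (3Z,7E,11R)-1-iodo-13,13-dimethoxy-4,8-dimethyl-11-(6-methylhepta-1,5-dien-2-yl)trideca-3,7-diene
Conditions: I2, PPh3, imidazole, CH2Cl2, 0 °C
Reagents that add atoms: iodine II
Why: Appel-type (Garegg–Samuelsson) iodination of the primary alcohol under non-acidic conditions.

Step 11
Reactants: 18 (3Z,7E,11R)-1-iodo-13,13-dimethoxy-4,8-dimethyl-11-(6-methylhepta-1,5-dien-2-yl)trideca-3,7-diene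
Product: 19 methyl (5Z,9E,13R)-2-(dimethoxyphosphoryl)-15,15-dimethoxy-6,10-dimethyl-13-(6-methylhepta-1,5-dien-2-yl)pentadeca-5,9-dienoate (both C2 epimers)
Conditions: (MeO)2P(O)CH2CO2Me (3 equiv), NaH (2.5 equiv), THF–DMSO, 50 °C
Reagents that add atoms: trimethyl phosphonoacetate COC(=O)CP(=O)(OC)OC
Why: SN2 alkylation of the phosphonoacetate anion by the primary iodide, with excess phosphonate to suppress dialkylation.

Step 12
Reactants: 19 methyl (5Z,9E,13R)-2-(dimethoxyphosphoryl)-15,15-dimethoxy-6,10-dimethyl-13-(6-methylhepta-1,5-dien-2-yl)pentadeca-5,9-dienoate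
Product: 20 methyl (5Z,9E,13R)-2-(dimethoxyphosphoryl)-6,10-dimethyl-13-(6-methylhepta-1,5-dien-2-yl)-15-oxopentadeca-5,9-dienoate
Conditions: PPTS, acetone–H2O, 40 °C
Reagents that add atoms: water O
Why: Mild acid hydrolysis of the dimethyl acetal frees the aldehyde; the stereocentre is β to it and cannot epimerise.

Step 13
Reactants: 20 methyl (5Z,9E,13R)-2-(dimethoxyphosphoryl)-6,10-dimethyl-13-(6-methylhepta-1,5-dien-2-yl)-15-oxopentadeca-5,9-dienoate
Product: 21 methyl (1E,4R,7E,11Z)-7,11-dimethyl-4-(6-methylhepta-1,5-dien-2-yl)cyclotetradeca-1,7,11-triene-1-carboxylate (target)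
Conditions: LiCl, DBU, MeCN, 1 mM (slow addition), rt
Reagents that add atoms: none
Why: Intramolecular Horner–Wadsworth–Emmons olefination (Masamune–Roush conditions, high dilution) closes the 14-membered ring and gives the E enoate with the ester trans to C2, as expected for an α-alkyl phosphonoacetate.

**Compound list**

1 | (R)-(+)-limonene, (4R)-1-methyl-4-(prop-1-en-2-yl)cyclohex-1-ene | CC1=CC[C@@H](CC1)C(C)=C | starting material
2 | 10-lithiolimonene, [2-[(1R)-4-methylcyclohex-3-en-1-yl]prop-2-en-1-yl]lithium (TMEDA complex) | [Li]CC(=C)[C@H]1CC=C(C)CC1 | intermediate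
3 | (4R)-4-(3-bromoprop-1-en-2-yl)-1-methylcyclohex-1-ene | BrCC(=C)[C@H]1CC=C(C)CC1 | intermediate
4 | (4R)-4-(4,4-dimethylhexa-1,5-dien-2-yl)-1-methylcyclohex-1-ene | C=CC(C)(C)CC(=C)[C@H]1CC=C(C)CC1 | intermediate
5 | (4R)-4-(4,4-dimethylhexa-1,5-dien-2-yl)-1-methyl-7-oxabicyclo[4.1.0]heptane (epoxide diastereomers) | C=CC(C)(C)CC(=C)[C@H]1CC2OC2(C)CC1 | intermediate
6 | (3R)-3-(4,4-dimethylhexa-1,5-dien-2-yl)-6-oxoheptanal | O=CC[C@@H](CCC(C)=O)C(=C)CC(C)(C)C=C | intermediate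
7 | (5R)-7,7-dimethoxy-5-(4,4-dimethylhexa-1,5-dien-2-yl)heptan-2-one | COC(OC)C[C@@H](CCC(C)=O)C(=C)CC(C)(C)C=C | intermediate
8 | (5R)-7,7-dimethoxy-5-(6-methylhepta-1,5-dien-2-yl)heptan-2-one | COC(OC)C[C@@H](CCC(C)=O)C(=C)CCC=C(C)C | intermediate
9 | diethyl (5R)-7,7-dimethoxy-5-(6-methylhepta-1,5-dien-2-yl)hept-1-en-2-yl phosphate | COC(OC)C[C@@H](CCC(=C)OP(=O)(OCC)OCC)C(=C)CCC=C(C)C | intermediate
10 | (5R)-7,7-dimethoxy-5-(6-methylhepta-1,5-dien-2-yl)hept-1-yne | COC(OC)C[C@@H](CCC#C)C(=C)CCC=C(C)C | intermediate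
11 | [(1E,5R)-7,7-dimethoxy-2-methyl-5-(6-methylhepta-1,5-dien-2-yl)hept-1-en-1-yl]dimethylalumane | COC(OC)C[C@@H](CC/C(C)=C/[Al](C)C)C(=C)CCC=C(C)C | intermediate
12 | (3E,7R)-9,9-dimethoxy-4-methyl-7-(6-methylhepta-1,5-dien-2-yl)non-3-en-1-ol | COC(OC)C[C@@H](CC/C(C)=C/CCO)C(=C)CCC=C(C)C | intermediate
13 | (3E,7R)-1-bromo-9,9-dimethoxy-4-methyl-7-(6-methylhepta-1,5-dien-2-yl)non-3-ene | COC(OC)C[C@@H](CC/C(C)=C/CCBr)C(=C)CCC=C(C)C | intermediate
14 | [(3E,7R)-9,9-dimethoxy-4-methyl-7-(6-methylhepta-1,5-dien-2-yl)non-3-en-1-yl]magnesium bromide | COC(OC)C[C@@H](CC/C(C)=C/CC[Mg]Br)C(=C)CCC=C(C)C | intermediate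
15 | [(3E,7R)-9,9-dimethoxy-4-methyl-7-(6-methylhepta-1,5-dien-2-yl)non-3-en-1-yl]copper (MgBr2 complex) | COC(OC)C[C@@H](CC/C(C)=C/CC[Cu])C(=C)CCC=C(C)C | intermediate
16 | [(1Z,5E,9R)-11,11-dimethoxy-2,6-dimethyl-9-(6-methylhepta-1,5-dien-2-yl)undeca-1,5-dien-1-yl]copper | COC(OC)C[C@@H](CC/C(C)=C/CC/C(C)=C\[Cu])C(=C)CCC=C(C)C | intermediate
17 | (3Z,7E,11R)-13,13-dimethoxy-4,8-dimethyl-11-(6-methylhepta-1,5-dien-2-yl)trideca-3,7-dien-1-ol | COC(OC)C[C@@H](CC/C(C)=C/CC/C(C)=C\CCO)C(=C)CCC=C(C)C | intermediate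
18 | (3Z,7E,11R)-1-iodo-13,13-dimethoxy-4,8-dimethyl-11-(6-methylhepta-1,5-dien-2-yl)trideca-3,7-diene | COC(OC)C[C@@H](CC/C(C)=C/CC/C(C)=C\CCI)C(=C)CCC=C(C)C | intermediate
19 | methyl (5Z,9E,13R)-2-(dimethoxyphosphoryl)-15,15-dimethoxy-6,10-dimethyl-13-(6-methylhepta-1,5-dien-2-yl)pentadeca-5,9-dienoate | COC(OC)C[C@@H](CC/C(C)=C/CC/C(C)=C\CCC(C(=O)OC)P(=O)(OC)OC)C(=C)CCC=C(C)C | intermediate
20 | methyl (5Z,9E,13R)-2-(dimethoxyphosphoryl)-6,10-dimethyl-13-(6-methylhepta-1,5-dien-2-yl)-15-oxopentadeca-5,9-dienoate | O=CC[C@@H](CC/C(C)=C/CC/C(C)=C\CCC(C(=O)OC)P(=O)(OC)OC)C(=C)CCC=C(C)C | intermediate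
21 | methyl (1E,4R,7E,11Z)-7,11-dimethyl-4-(6-methylhepta-1,5-dien-2-yl)cyclotetradeca-1,7,11-triene-1-carboxylate | C=C(CCC=C(C)C)[C@H]1C/C=C(/C(=O)OC)CC/C=C(/C)CC/C=C(\C)CC1 | target

**Summary**

Total step count: 13. Longest linear sequence: 13 (steps 1–13 from (R)-limonene).

Steps most likely to fail, each with a fallback:

- **Step 2** (regiochemistry of the allyl–allyl coupling and Wurtz-type homocoupling; the minor linear isomer would be over-oxidised in step 3). Fallback: set out from 1. Lithio compound 2 is alkylated with allyl bromide to (4R)-4-(hexa-1,5-dien-2-yl)-1-methylcyclohex-1-ene F1. m-CPBA converts it into the ring epoxide (4R)-4-(hexa-1,5-dien-2-yl)-1-methyl-7-oxabicyclo[4.1.0]heptane F2, and H5IO6 cleaves this to (3R)-3-(hexa-1,5-dien-2-yl)-6-oxoheptanal F3. Acetalisation as in step 4 gives (5R)-5-(hexa-1,5-dien-2-yl)-7,7-dimethoxyheptan-2-one F4. Cross-metathesis of its monosubstituted olefin with 2-methyl-2-butene (Grubbs II) installs the isopropylidene end and comes back to the route at 8.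

- **Step 9** (functionalised Grignard, slow carbocupration, and an alkenylcopper that opens oxirane poorly). Fallback: set out from 13 and proceed through 14–16 as before, but quench 16 with iodine to give (1Z,5E,9R)-1-iodo-11,11-dimethoxy-2,6-dimethyl-9-(6-methylhepta-1,5-dien-2-yl)undeca-1,5-diene F5. Iodine–lithium exchange (t-BuLi, −78 °C) gives the configurationally stable [(1Z,5E,9R)-11,11-dimethoxy-2,6-dimethyl-9-(6-methylhepta-1,5-dien-2-yl)undeca-1,5-dien-1-yl]lithium F6, which opens oxirane under BF3·OEt2 activation and comes back at 17.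

- **Step 13** (oligomerisation and E/Z control in the macrocyclisation). Fallback: set out from 18. Alkylation of methyl (triphenylphosphoranylidene)acetate gives [(5Z,9E,13R)-1,15,15-trimethoxy-6,10-dimethyl-13-(6-methylhepta-1,5-dien-2-yl)-1-oxopentadeca-5,9-dien-2-yl]triphenylphosphonium iodide F7. Mild acid hydrolysis of the acetal gives [(5Z,9E,13R)-1-methoxy-6,10-dimethyl-13-(6-methylhepta-1,5-dien-2-yl)-1,15-dioxopentadeca-5,9-dien-2-yl]triphenylphosphonium iodide F8. Slow addition to K2CO3 at high dilution generates the stabilised ylide methyl (5Z,9E,13R)-6,10-dimethyl-13-(6-methylhepta-1,5-dien-2-yl)-15-oxo-2-(triphenyl-λ5-phosphanylidene)pentadeca-5,9-dienoate F9, which closes by salt-free intramolecular Wittig reaction and comes back at 21.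

Further compounds
F1 | step 2 | (4R)-4-(hexa-1,5-dien-2-yl)-1-methylcyclohex-1-ene | C=CCCC(=C)[C@H]1CC=C(C)CC1
F2 | step 2 | (4R)-4-(hexa-1,5-dien-2-yl)-1-methyl-7-oxabicyclo[4.1.0]heptane | C=CCCC(=C)[C@H]1CC2OC2(C)CC1
F3 | step 2 | (3R)-3-(hexa-1,5-dien-2-yl)-6-oxoheptanal | O=CC[C@@H](CCC(C)=O)C(=C)CCC=C
F4 | step 2 | (5R)-5-(hexa-1,5-dien-2-yl)-7,7-dimethoxyheptan-2-one | COC(OC)C[C@@H](CCC(C)=O)C(=C)CCC=C
F5 | step 9 | (1Z,5E,9R)-1-iodo-11,11-dimethoxy-2,6-dimethyl-9-(6-methylhepta-1,5-dien-2-yl)undeca-1,5-diene | COC(OC)C[C@@H](CC/C(C)=C/CC/C(C)=C\I)C(=C)CCC=C(C)C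
F6 | step 9 | [(1Z,5E,9R)-11,11-dimethoxy-2,6-dimethyl-9-(6-methylhepta-1,5-dien-2-yl)undeca-1,5-dien-1-yl]lithium | COC(OC)C[C@@H](CC/C(C)=C/CC/C(C)=C\[Li])C(=C)CCC=C(C)C
F7 | step 13 | [(5Z,9E,13R)-1,15,15-trimethoxy-6,10-dimethyl-13-(6-methylhepta-1,5-dien-2-yl)-1-oxopentadeca-5,9-dien-2-yl]triphenylphosphonium iodide | COC(OC)C[C@@H](CC/C(C)=C/CC/C(C)=C\CCC(C(=O)OC)[P+](c1ccccc1)(c1ccccc1)c1ccccc1)C(=C)CCC=C(C)C.[I-]
F8 | step 13 | [(5Z,9E,13R)-1-methoxy-6,10-dimethyl-13-(6-methylhepta-1,5-dien-2-yl)-1,15-dioxopentadeca-5,9-dien-2-yl]triphenylphosphonium iodide | O=CC[C@@H](CC/C(C)=C/CC/C(C)=C\CCC(C(=O)OC)[P+](c1ccccc1)(c1ccccc1)c1ccccc1)C(=C)CCC=C(C)C.[I-]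
F9 | step 13 | methyl (5Z,9E,13R)-6,10-dimethyl-13-(6-methylhepta-1,5-dien-2-yl)-15-oxo-2-(triphenyl-λ5-phosphanylidene)pentadeca-5,9-dienoate | O=CC[C@@H](CC/C(C)=C/CC/C(C)=C\CCC(C(=O)OC)=P(c1ccccc1)(c1ccccc1)c1ccccc1)C(=C)CCC=C(C)C
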